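**Retrosynthetic overview**
1. Feature: in the 2,3-dihydrobenzofuran core, C3 is bonded to ring A through C3a and carries one oxygenated carbon (C3–CH2O), while the adjacent C2 holds O1 and ring B. This is the footprint of a flavanone in which C4a has moved from the carbonyl carbon C4 to C3 and C4 has left the ring as an ester.
2. Late disconnections: the feruloyl ester (chain oxygen) and the p-coumaroyl ester (C3–CH2O) are cut back to the free acids. They are joined by two phenol-tolerant Mitsunobu esterifications, and a tert-butyldiphenylsilyl ether on the chain keeps the two primary alcohols apart.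
3. Key disconnection: C3–C3a, made by a trivalent-iodine oxidative 1,2-shift that contracts the pyranone of an (R)-flavanone to the trans dihydrofuran ester. C2 passes its configuration on to C3.
4. The C2–aryl bond, the only catalyst-set stereocentre, comes from Pd–pyridinooxazoline conjugate addition of an O-acetylated arylboronic acid to a chromone. The chromone comes from 2'-hydroxy-3'-methoxyacetophenone by para-bromination, enaminone cyclisation and B-alkyl Suzuki–Miyaura coupling.
5. Ring order: rings A and B are bought. The pyranone ring is closed first (step 2) and contracted to the dihydrofuran ring in step 8; no other ring is formed.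

Key step: step 8

Assumption: the SMILES reads as (2R,3S), trans. (S)-t-BuPyOx is taken to deliver the aryl group to the chromone face that gives the (R)-flavanone, the same facial sense as with cyclic enones; if the sense proves opposite, the (R)-ligand is used and nothing else changes.

**Step 1**
Reactants: 1 1-(2-hydroxy-3-methoxyphenyl)ethan-1-one
Product: 2 1-(5-bromo-2-hydroxy-3-methoxyphenyl)ethan-1-one
Conditions: NBS (1.05 equiv), MeCN, 0 °C to rt
Reagents that add atoms: N-bromosuccinimide, O=C1CCC(=O)N1Br
Why: Electrophilic aromatic bromination is steered by the strongest donor, the hydroxyl group, whose two ortho positions are occupied, so bromine enters para to it (C5, also meta to the acetyl group), as in the bromination of o-vanillin.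

**Step 2**
Reactants: 2 1-(5-bromo-2-hydroxy-3-methoxyphenyl)ethan-1-one
Product: 4 6-bromo-8-methoxy-4H-chromen-4-one, via enaminone 3 (not isolated)
Conditions: Me2NCH(OMe)2 (2 equiv), toluene, 95 °C; concentrate; then conc. HCl, CH2Cl2, 40 °C
Reagents that add atoms: N,N-dimethylformamide dimethyl acetal, COC(OC)N(C)C
Why: Condensation of the methyl ketone with the amide acetal gives the enaminone, and acid then drives conjugate addition of the phenol oxygen and loss of dimethylamine (addition–elimination), the standard enaminone route that closes the pyranone ring of a 2,3-unsubstituted chromone.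

**Step 3**
Reactants: 5 allyl alcohol
Product: 6 (allyloxy)(tert-butyl)diphenylsilane
Conditions: TBDPSCl (1.05 equiv), imidazole (2 equiv), CH2Cl2, 0 °C to rt
Reagents that add atoms: tert-butyldiphenylsilyl chloride, CC(C)(C)[Si](Cl)(c1ccccc1)c1ccccc1
Why: Routine imidazole-promoted silylation of a primary alcohol, chosen because this ether is the most acid-stable of the common silyl groups yet leaves with fluoride.

**Step 4**
Reactants: 6 (allyloxy)(tert-butyl)diphenylsilane; 4 6-bromo-8-methoxy-4H-chromen-4-one
Product: 8 6-[3-(tert-butyldiphenylsilyloxy)propyl]-8-methoxy-4H-chromen-4-one, via B-alkyl borane 7 (not isolated)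
Conditions: 6 (1.3 equiv), 9-BBN (0.5 M in THF, 1.25 equiv), 0 °C to rt; then 4, PdCl2(dppf) (5 mol %), K3PO4 (3 M aq., 2 equiv), DMF, 60 °C
Reagents that add atoms: 9-borabicyclo[3.3.1]nonane, B1C2CCCC1CCC2 (its atoms stay only in 7)
Why: Anti-Markovnikov hydroboration puts boron on the terminal carbon and the B-alkyl Suzuki–Miyaura coupling then joins that sp3 carbon to C6 of the bromochromone, halochromones being established coupling partners under carbonate or phosphate bases.

**Step 5**
Reactants: 9 2-methoxy-4-(4,4,5,5-tetramethyl-1,3,2-dioxaborolan-2-yl)phenol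
Product: 10 2-methoxy-4-(4,4,5,5-tetramethyl-1,3,2-dioxaborolan-2-yl)phenyl acetate
Conditions: Ac2O (1.5 equiv), pyridine, CH2Cl2, 0 °C to rt
Reagents that add atoms: acetic anhydride, CC(=O)OC(C)=O
Why: Simple O-acylation of the phenol, which masks it from the later oxidant and makes ring B a poorer migrating group.

**Step 6**
Reactants: 10 2-methoxy-4-(4,4,5,5-tetramethyl-1,3,2-dioxaborolan-2-yl)phenyl acetate
Product: 11 (4-acetoxy-3-methoxyphenyl)boronic acid
Conditions: NaIO4 (3 equiv), THF–H2O 4:1, rt; then 1 M HCl, rt
Reagents that add atoms: water, O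
Why: Oxidative pinacol cleavage, in which periodate destroys the pinacol released by the hydrolysis equilibrium and frees the boronic acid, which transmetallates to cationic palladium far more readily than the pinacol ester, while the aryl acetate tolerates the brief dilute acid.

**Step 7**
Reactants: 8 6-[3-(tert-butyldiphenylsilyloxy)propyl]-8-methoxy-4H-chromen-4-one; 11 (4-acetoxy-3-methoxyphenyl)boronic acid
Product: 12 (R)-2-(4-acetoxy-3-methoxyphenyl)-6-[3-(tert-butyldiphenylsilyloxy)propyl]-8-methoxychroman-4-one
Conditions: 11 (2 equiv), Pd(OCOCF3)2 (5 mol %), (S)-4-tert-butyl-2-(pyridin-2-yl)-4,5-dihydrooxazole [(S)-t-BuPyOx, 6 mol %], NH4PF6 (30 mol %), H2O (5 equiv), ClCH2CH2Cl, 60 °C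
Reagents that add atoms: none
Why: Asymmetric conjugate addition of an arylboronic acid to a chromone under cationic divalent palladium–pyridinooxazoline catalysis (transmetallation, enantiodetermining arylpalladation of C2=C3, protonolysis of the palladium enolate by water), in which the tert-butyl group of the ligand shields one face of the bound chromone and so sets C2 as R.

**Step 8**
Reactants: 12 (R)-2-(4-acetoxy-3-methoxyphenyl)-6-[3-(tert-butyldiphenylsilyloxy)propyl]-8-methoxychroman-4-one
Product: 15 methyl (2R,3R)-2-(4-acetoxy-3-methoxyphenyl)-5-[3-(tert-butyldiphenylsilyloxy)propyl]-7-methoxy-2,3-dihydrobenzofuran-3-carboxylate (trans), via methyl enol ether 13 (not isolated), via iodanyl ketal 14 (not isolated)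
Conditions: PhI(OAc)2 (1.3 equiv), conc. H2SO4 (cat.), HC(OMe)3, 0 °C to rt; aq. NaHCO3 quench
Reagents that add atoms: trimethyl orthoformate, COC(OC)OC; (diacetoxyiodo)benzene, CC(=O)OI(OC(C)=O)c1ccccc1 (its atoms stay only in 14)
Why: Acid and orthoformate turn the C4 ketone into the 4-methoxy-2H-chromene 13, whose C3 attacks the acid-activated λ3-iodane on the face away from the pseudo-equatorial C2 aryl group while methanol caps C4, giving the 2,3-trans iodanyl ketal 14. In the diequatorial half-chair of 14 the C4–C4a bond lies antiperiplanar to the C3–I bond, so C4a (made nucleophilic by the ortho ring oxygen O1) shifts from C4 to C3 through a phenonium-type bridge as iodobenzene leaves, and the dimethoxycarbenium ion left at the old C4 gives up one methyl group to acetate and becomes the methyl ester. The closest known reaction type is the oxidative 1,2-aryl shift of aryl ketones and flavanones with trivalent iodine or trivalent thallium reagents in trimethyl orthoformate. The dihydrofuran ring is closed by contraction of the pyranone from six to five members (C3–C3a made, C4–C4a broken), not by a cyclisation. C3 is set by substrate control, since anti iodination relative to the C2 aryl group followed by inversion during the migration places the ester trans to that aryl group, so (R)-C2, itself untouched, gives (2R,3R)-15. The step needs C4a to migrate in preference to the C2 aryl group (isoflavone path) and to elimination (flavone path), which is secured by the acetate on the ring B oxygen lowering the migratory aptitude of that ring, and no free phenol is exposed to the oxidant.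

**Step 9**
Reactants: 15 methyl (2R,3R)-2-(4-acetoxy-3-methoxyphenyl)-5-[3-(tert-butyldiphenylsilyloxy)propyl]-7-methoxy-2,3-dihydrobenzofuran-3-carboxylate
Product: 16 4-{(2R,3S)-5-[3-(tert-butyldiphenylsilyloxy)propyl]-3-(hydroxymethyl)-7-methoxy-2,3-dihydrobenzofuran-2-yl}-2-methoxyphenol
Conditions: LiAlH4 (3 equiv), THF, 0 °C; aq. KNaC4H4O6 (potassium sodium tartrate) work-up
Reagents that add atoms: none
Why: Hydride reduction turns the methyl ester into the primary alcohol and cleaves the aryl acetate in the same operation, leaving the alkyl silyl ether and both stereocentres untouched (the C3 descriptor changes from R to S only through the priority rules).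

**Step 10**
Reactants: 16 4-{(2R,3S)-5-[3-(tert-butyldiphenylsilyloxy)propyl]-3-(hydroxymethyl)-7-methoxy-2,3-dihydrobenzofuran-2-yl}-2-methoxyphenol; 17 p-coumaric acid
Product: 18 {(2R,3S)-5-[3-(tert-butyldiphenylsilyloxy)propyl]-2-(4-hydroxy-3-methoxyphenyl)-7-methoxy-2,3-dihydrobenzofuran-3-yl}methyl (E)-3-(4-hydroxyphenyl)prop-2-enoate
Conditions: 17 (1.3 equiv), PPh3 (1.4 equiv), DIAD (1.4 equiv, slow addition), THF, 0 °C to rt
Reagents that add atoms: none
Why: In this Mitsunobu esterification the carboxylic acid (pKa about 4.5) is far more acidic than the phenols (pKa about 10) and protonates the betaine, so carboxylate and not phenoxide displaces the primary alkoxyphosphonium ion, and substitution at the CH2 group touches no stereocentre.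

**Step 11**
Reactants: 18 {(2R,3S)-5-[3-(tert-butyldiphenylsilyloxy)propyl]-2-(4-hydroxy-3-methoxyphenyl)-7-methoxy-2,3-dihydrobenzofuran-3-yl}methyl (E)-3-(4-hydroxyphenyl)prop-2-enoate
Product: 19 [(2R,3S)-2-(4-hydroxy-3-methoxyphenyl)-5-(3-hydroxypropyl)-7-methoxy-2,3-dihydrobenzofuran-3-yl]methyl (E)-3-(4-hydroxyphenyl)prop-2-enoate
Conditions: HF·pyridine, pyridine, THF, 0 °C to rt
Reagents that add atoms: none
Why: Fluoride-driven desilylation in a pyridine-buffered medium removes the only remaining protecting group without base, so the alkyl cinnamate, the alkene, the phenols and the benzylic C2–O1 bond are left alone.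

**Step 12**
Reactants: 19 [(2R,3S)-2-(4-hydroxy-3-methoxyphenyl)-5-(3-hydroxypropyl)-7-methoxy-2,3-dihydrobenzofuran-3-yl]methyl (E)-3-(4-hydroxyphenyl)prop-2-enoate; 20 ferulic acid
Product: 21 (+)-boehmenan X
Conditions: 20 (1.3 equiv), PPh3 (1.4 equiv), DIAD (1.4 equiv, slow addition), THF, 0 °C to rt
Reagents that add atoms: none
Why: A second chemoselective Mitsunobu esterification, in which the single unhindered primary alcohol is activated and captured by the feruloyl carboxylate while the three phenols stay as spectators for the same acidity reason as in step 10.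

**Compound list**
1 | 1-(2-hydroxy-3-methoxyphenyl)ethan-1-one | CC(=O)c1cccc(OC)c1O | starting material
2 | 1-(5-bromo-2-hydroxy-3-methoxyphenyl)ethan-1-one | CC(=O)c1cc(Br)cc(OC)c1O | intermediate
3 | (E)-1-(5-bromo-2-hydroxy-3-methoxyphenyl)-3-(dimethylamino)prop-2-en-1-one | CN(C)/C=C/C(=O)c1cc(Br)cc(OC)c1O | intermediate
4 | 6-bromo-8-methoxy-4H-chromen-4-one | O=c1ccoc2c(OC)cc(Br)cc12 | intermediate
5 | allyl alcohol | C=CCO | starting material
6 | (allyloxy)(tert-butyl)diphenylsilane | C=CCO[Si](c1ccccc1)(c1ccccc1)C(C)(C)C | intermediate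
7 | 9-[3-(tert-butyldiphenylsilyloxy)propyl]-9-borabicyclo[3.3.1]nonane | CC(C)(C)[Si](OCCCB1C2CCCC1CCC2)(c1ccccc1)c1ccccc1 | intermediate
8 | 6-[3-(tert-butyldiphenylsilyloxy)propyl]-8-methoxy-4H-chromen-4-one | O=c1ccoc2c(OC)cc(CCCO[Si](c3ccccc3)(c3ccccc3)C(C)(C)C)cc12 | intermediate
9 | 2-methoxy-4-(4,4,5,5-tetramethyl-1,3,2-dioxaborolan-2-yl)phenol | COc1cc(B2OC(C)(C)C(C)(C)O2)ccc1O | starting material
10 | 2-methoxy-4-(4,4,5,5-tetramethyl-1,3,2-dioxaborolan-2-yl)phenyl acetate | COc1cc(B2OC(C)(C)C(C)(C)O2)ccc1OC(C)=O | intermediate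
11 | (4-acetoxy-3-methoxyphenyl)boronic acid | COc1cc(B(O)O)ccc1OC(C)=O | intermediate
12 | (R)-2-(4-acetoxy-3-methoxyphenyl)-6-[3-(tert-butyldiphenylsilyloxy)propyl]-8-methoxychroman-4-one | O=C1C[C@H](c2ccc(OC(C)=O)c(OC)c2)Oc2c(OC)cc(CCCO[Si](c3ccccc3)(c3ccccc3)C(C)(C)C)cc21 | intermediate
13 | (R)-2-(4-acetoxy-3-methoxyphenyl)-6-[3-(tert-butyldiphenylsilyloxy)propyl]-4,8-dimethoxy-2H-chromene | COC1=C[C@H](c2ccc(OC(C)=O)c(OC)c2)Oc2c(OC)cc(CCCO[Si](c3ccccc3)(c3ccccc3)C(C)(C)C)cc21 | intermediate
14 | (2S,3S)-3-[acetoxy(phenyl)-λ3-iodanyl]-2-(4-acetoxy-3-methoxyphenyl)-6-[3-(tert-butyldiphenylsilyloxy)propyl]-4,4,8-trimethoxychromane (2,3-trans) | COC1(OC)[C@@H](I(OC(C)=O)c2ccccc2)[C@H](c2ccc(OC(C)=O)c(OC)c2)Oc2c(OC)cc(CCCO[Si](c3ccccc3)(c3ccccc3)C(C)(C)C)cc21 | intermediate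
15 | methyl (2R,3R)-2-(4-acetoxy-3-methoxyphenyl)-5-[3-(tert-butyldiphenylsilyloxy)propyl]-7-methoxy-2,3-dihydrobenzofuran-3-carboxylate | CC(C)(C)[Si](OCCCc1cc(OC)c2c(c1)[C@@H](C(=O)OC)[C@H](c1ccc(OC(C)=O)c(OC)c1)O2)(c1ccccc1)c1ccccc1 | intermediate
16 | 4-{(2R,3S)-5-[3-(tert-butyldiphenylsilyloxy)propyl]-3-(hydroxymethyl)-7-methoxy-2,3-dihydrobenzofuran-2-yl}-2-methoxyphenol | CC(C)(C)[Si](OCCCc1cc(OC)c2c(c1)[C@@H](CO)[C@H](c1ccc(O)c(OC)c1)O2)(c1ccccc1)c1ccccc1 | intermediate
17 | p-coumaric acid | O=C(O)/C=C/c1ccc(O)cc1 | starting material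
18 | {(2R,3S)-5-[3-(tert-butyldiphenylsilyloxy)propyl]-2-(4-hydroxy-3-methoxyphenyl)-7-methoxy-2,3-dihydrobenzofuran-3-yl}methyl (E)-3-(4-hydroxyphenyl)prop-2-enoate | CC(C)(C)[Si](OCCCc1cc(OC)c2c(c1)[C@@H](COC(=O)/C=C/c1ccc(O)cc1)[C@H](c1ccc(O)c(OC)c1)O2)(c1ccccc1)c1ccccc1 | intermediate
19 | [(2R,3S)-2-(4-hydroxy-3-methoxyphenyl)-5-(3-hydroxypropyl)-7-methoxy-2,3-dihydrobenzofuran-3-yl]methyl (E)-3-(4-hydroxyphenyl)prop-2-enoate | OCCCc1cc(OC)c2c(c1)[C@@H](COC(=O)/C=C/c1ccc(O)cc1)[C@H](c1ccc(O)c(OC)c1)O2 | intermediate
20 | ferulic acid | COc1cc(/C=C/C(=O)O)ccc1O | starting material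
21 | (+)-boehmenan X, the (2R,3S) chain feruloyl and C3-CH2O p-coumaroyl diester | COc1cc(/C=C/C(=O)OCCCc2cc(OC)c3c(c2)[C@@H](COC(=O)/C=C/c2ccc(O)cc2)[C@H](c2ccc(O)c(OC)c2)O3)ccc1O | target

**Step count**
Total step count: 12.
Longest linear sequence: 9 steps (steps 1, 2, 4, 7, 8, 9, 10, 11, 12).

**Steps most likely to fail**

Step 8.
- What may go wrong: the C2 aryl group may shift in place of C4a, or the iodanyl intermediate may eliminate towards the flavone. Prolonged acid may also open the flavanone reversibly, with erosion of ee. It may strip the acetate, exposing a phenol to the oxidant, or remove the silyl ether.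

Step 7.
- What may go wrong: poor facial selectivity with the 8-methoxy group close to the coordinating ring oxygen, or partial racemisation through reversible ring opening at 60 °C.
- Fallback: it sets out from 8 (with 11) and obtains the configuration by kinetic resolution instead of asymmetric addition.
- The same addition with Pd(OCOCF3)2 and achiral 2,2'-bipyridine gives the racemic flavanone F1.
- Asymmetric transfer hydrogenation with RuCl(p-cymene)[(S,S)-TsDPEN] in HCO2H–Et3N, stopped near half conversion, should reduce the (S)-ketone to the cis-(2S,4S)-flavan-4-ol F2.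
- The unreacted (R)-ketone is separated by chromatography, which comes back to the route at 12. The catalyst enantiomer is exchanged if the matched pair proves to be the other one.

Step 10.
- What may go wrong: competing O-alkylation of a phenol by the activated alcohol, or elimination of the β-branched alkoxyphosphonium ion next to the benzylic C3–H.
- Fallback: it sets out from 16 (acyl donor from 17) and replaces alcohol activation by acyl transfer followed by selective aminolysis.
- 17 is acetylated (Ac2O, pyridine) to (E)-4-acetoxycinnamic acid F3 and converted with SOCl2 into (E)-4-acetoxycinnamoyl chloride F4.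
- 16 is acylated on both the primary alcohol and the ring B phenol (F4 2.5 equiv, Et3N, DMAP, CH2Cl2) to the bis(4-acetoxycinnamoyl) derivative F5.
- Pyrrolidine in CH2Cl2 at rt then cleaves only the aryl esters (two acetates and the aryl cinnamate) and leaves the alkyl cinnamate, which comes back to the route at 18.

**Further compounds**
F1 | step 7 | racemic 2-(4-acetoxy-3-methoxyphenyl)-6-[3-(tert-butyldiphenylsilyloxy)propyl]-8-methoxychroman-4-one | O=C1CC(c2ccc(OC(C)=O)c(OC)c2)Oc2c(OC)cc(CCCO[Si](c3ccccc3)(c3ccccc3)C(C)(C)C)cc21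
F2 | step 7 | (2S,4S)-2-(4-acetoxy-3-methoxyphenyl)-6-[3-(tert-butyldiphenylsilyloxy)propyl]-8-methoxychroman-4-ol (2,4-cis) | O[C@H]1C[C@@H](c2ccc(OC(C)=O)c(OC)c2)Oc2c(OC)cc(CCCO[Si](c3ccccc3)(c3ccccc3)C(C)(C)C)cc21
F3 | step 10 | (E)-4-acetoxycinnamic acid | CC(=O)Oc1ccc(/C=C/C(=O)O)cc1
F4 | step 10 | (E)-4-acetoxycinnamoyl chloride | CC(=O)Oc1ccc(/C=C/C(=O)Cl)cc1
F5 | step 10 | bis[(E)-4-acetoxycinnamoyl] derivative of 16 (esters at C3-CH2O and at the ring B phenol) | CC(C)(C)[Si](OCCCc1cc(OC)c2c(c1)[C@@H](COC(=O)/C=C/c1ccc(OC(C)=O)cc1)[C@H](c1ccc(OC(=O)/C=C/c3ccc(OC(C)=O)cc3)c(OC)c1)O2)(c1ccccc1)c1ccccc1
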